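**Strategy.** Superstolide A is cut into three pieces. These are a cis-decalin carrying both macrocycle arms (C7, C18), a C20–C27 amino-polyol stannane, and a C1–C5 iododienoic acid. Stille coupling (C19–C20), esterification (O23–C1) and a Suzuki ring closure (C5–C6) assemble the 16-membered lactone. Everything rests on bringing in the C13 oxygen late. O11 and O13 are cis and 1,3-related on ring A, so a silicon atom hung on O11 can reach only the C13–H bond on its own face. One iridium-catalysed C–H silylation turns the 13-deoxy decalin, as its O11 diethyl(hydrido)silyl ether, into an O11–Si–C13 oxasilolane. This fixes the site and configuration of the future carbamate carbon.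

Key step: step 13

**Remarks**
- Convention: superstolide numbering is used throughout. β is the decalin face that carries C7, C18, O11 and O13. α is the face that carries H9, H14, H17 and the C8 methyl group. Compounds 16 and 17 were checked centre by centre against 56 and agree with it.
- Conformation: the quaternary C8 is a tert-alkyl substituent on C9. It anchors ring A in the chair in which C8 and the cis-1,3 O11 are both equatorial. A chair with axial O11 would place C8, O11 and the β hydrogen at C13 triaxial, which is out of reach. The silylation therefore has to pass through the ring A boat with C9 and C12 as bow and stern.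
- Design of the precursor: 16 carries the smaller TBS group on the β-face arm (O18) and the large TIPS group on the remote neopentyl O7. It has no arene, no carbonyl group and no primary γ C–H bond. Free Et2SiH2 is stripped off before heating, and the later oxidation is fluoride-free.
- Assumption: the sense of induction in step 5 is assigned from the usual binding model of the oxazaborolidinium catalyst with enones (boron on the carbonyl lone pair syn to the reacting C=C, α-C–H···O contact, one face shielded by a phenyl group). Should the opposite sense be found, the equally available (R)-catalyst is to be used.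

**Route**

Step 1
Reactants: 1 benzoic acid
Product: 2 1-methylcyclohexa-2,5-diene-1-carboxylic acid
Conditions: Li, NH3(l)/THF, −78 °C; MeI; aq HCl
Reagents that add atoms: iodomethane (CI)
Why: Birch reductive alkylation: dissolving-metal reduction of the benzoate gives the carboxylate-stabilised dienolate, which is methylated at the ipso carbon (future C8) to the achiral 1,4-diene.

Step 2
Reactants: 2 1-methylcyclohexa-2,5-diene-1-carboxylic acid
Product: 3 methyl 1-methylcyclohexa-2,5-diene-1-carboxylate
Conditions: MeI, K2CO3, DMF, rt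
Reagents that add atoms: iodomethane (CI)
Why: SN2 O-alkylation of the carboxylate esterifies the hindered acid without strong acid that could isomerise the skipped diene.

Step 3
Reactants: 3 methyl 1-methylcyclohexa-2,5-diene-1-carboxylate
Product: 4 methyl 1-methyl-4-oxocyclohexa-2,5-diene-1-carboxylate
Conditions: Rh2(cap)4 (1 mol %), t-BuOOH (70% aq), CH2Cl2, rt
Reagents that add atoms: tert-butyl hydroperoxide (CC(C)(C)OO)
Why: Radical allylic oxidation: the tert-butylperoxyl chain attacks the only doubly allylic CH2 group and the quaternary carbon blocks aromatisation, so the cross-conjugated and still achiral dienone results.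

Step 4
Reactants: 5 but-3-en-2-one
Product: 6 2-(tert-butyldimethylsilyloxy)buta-1,3-diene
Conditions: TBSOTf, Et3N, Et2O, 0 °C
Reagents that add atoms: tert-butyldimethylsilyl triflate (CC(C)(C)[Si](C)(C)OS(=O)(=O)C(F)(F)F)
Why: Soft enolisation and O-silylation of the methyl ketone (silyl enol ether formation) gives the 2-silyloxydiene, TBS being chosen over TMS so that the enol ether formed in step 5 can mask the C11 ketone up to step 9.

Step 5
Reactants: 4 methyl 1-methyl-4-oxocyclohexa-2,5-diene-1-carboxylate; 6 2-(tert-butyldimethylsilyloxy)buta-1,3-diene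
Product: 7 cis-decalin enone ester (C15 ketone; C16=C17; C8 with α-CH3 and β-CO2Me; H9 and H14 α; TBS enol ether C11=C12)
Conditions: (S)-o-tolyl-CBS oxazaborolidine (20 mol %), Tf2NH (18 mol %), CH2Cl2, −78 → −40 °C
Reagents that add atoms: none
Why: Catalytic enantioselective Diels–Alder reaction (chiral oxazaborolidinium Lewis acid, established for cyclic enones, quinones and quinone monoketals with 2-silyloxydienes): the nucleophilic CH2 terminus of 6 bonds to C9 (para rule, oxygen at C11), suprafacial addition makes the fusion cis, the diene enters anti to the C8 methyl group past the flat, smaller and electron-withdrawing ester, and the catalyst selects one of the two enantiotopic C=C bonds, so C8, C9 and C14 are set together.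

Step 6
Reactants: 7 cis-decalin enone ester
Product: 8 diol (C15 β-OH; C7 CH2OH; C16=C17; TBS enol ether kept)
Conditions: DIBAL-H (5 equiv), CH2Cl2, −78 → 0 °C; aq work-up
Reagents that add atoms: none
Why: 1,2-Reduction of the enone and full reduction of the ester by DIBAL-H, hydride reaching C15 from the convex α face of the cis-fused bicycle so that the C15 hydroxyl is β, while the silyl enol ether is inert.

Step 7
Reactants: 8 diol
Product: 9 C7 TIPS ether (free C15 β-OH)
Conditions: TIPSOTf (1.05 equiv), 2,6-lutidine, CH2Cl2, −78 °C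
Reagents that add atoms: triisopropylsilyl triflate (CC(C)[Si](C(C)C)(C(C)C)OS(=O)(=O)C(F)(F)F)
Why: Steric differentiation in O-silylation: the bulky silyl triflate takes the primary hydroxyl in preference to the secondary allylic hydroxyl buried on the concave face next to the ring fusion.

Step 8
Reactants: 9 C7 TIPS ether
Product: 10 C15 β-(tributylstannyl)methyl ether
Conditions: KH, THF, 0 °C; Bu3SnCH2I, 18-crown-6 (cat.), rt
Reagents that add atoms: tributyl(iodomethyl)stannane (CCCC[Sn](CI)(CCCC)CCCC)
Why: Williamson etherification of the potassium alkoxide with the reactive primary iodide installs the carbanion precursor without touching the silyl ether or the enol ether.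

Step 9
Reactants: 10 C15 β-(tributylstannyl)methyl ether
Product: 12 hydroxy ketone (C11 ketone; C17 β-CH2OH; C15=C16; C7 OTIPS), via homoallylic alcohol enol ether 11 (not isolated)
Conditions: n-BuLi, THF, −78 °C; then 1 M aq HCl, 0 °C → rt
Reagents that add atoms: none
Why: Wittig–Still [2,3]-sigmatropic rearrangement: tin–lithium exchange gives the α-alkoxy carbanion, which moves suprafacially from the β C15–O bond to C17, so C18 arrives β (cis to C7) and the alkene shifts to C15=C16, and the acidic quench hydrolyses the enol ether to the C11 ketone.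

Step 10
Reactants: 12 hydroxy ketone
Product: 13 ketone (C11 ketone; C18 OTBS; C7 OTIPS)
Conditions: TBSCl, imidazole, DMF, rt
Reagents that add atoms: tert-butyldimethylsilyl chloride (CC(C)(C)[Si](C)(C)Cl)
Why: Standard O-silylation of the only hydroxyl gives an arm that can later be freed in the presence of the TIPS ether.

Step 11
Reactants: 13 ketone
Product: 14 13-deoxy alcohol (C11 β-OH; equatorial)
Conditions: NaBH4, MeOH/CH2Cl2, −78 → −20 °C
Reagents that add atoms: none
Why: Small-hydride reduction of a cyclohexanone by axial attack from the convex α face gives the equatorial β alcohol and sets C11.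

Step 12
Reactants: 14 13-deoxy alcohol; 15 diethylsilane
Product: 16 C11 diethyl(hydrido)silyl ether of the 13-deoxy cis-decalin
Conditions: [Ir(cod)OMe]2 (0.5 mol %), THF, rt; volatiles removed in vacuo
Reagents that add atoms: none
Why: Iridium-catalysed dehydrogenative O-silylation of the alcohol stops at the monoalkoxysilane, and evaporation removes excess Et2SiH2 that could otherwise hydrosilylate the ring alkene on heating.

Step 13
Reactants: 16 C11 diethyl(hydrido)silyl ether
Product: 17 oxasilolane (O11–SiEt2–C13 bridge on the β face)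
Conditions: [Ir(cod)OMe]2 (4 mol %), 3,4,7,8-tetramethyl-1,10-phenanthroline (9 mol %), norbornene (2 equiv), THF, 120 °C, sealed tube
Reagents that add atoms: none
Why: The Si–H bond of 16 adds to the phenanthroline-ligated iridium silyl complex, hydride is passed to norbornene, the β C13–H bond is cleaved within a six-membered Ir–Si–O11–C11–C12–C13 metallacycle, and C–Si reductive elimination releases 17 and norbornane. The closest known reaction is the iridium-catalysed hydroxyl-directed silylation of secondary γ C–H bonds of (hydrido)silyl ethers, which tolerates silyl ethers and hindered alkenes. The one new ring, the five-membered 1,2-oxasilolane, closes by this intramolecular C–H silylation and bridges C11 and C13 as a 6-oxa-7-silabicyclo[3.2.1]octane. The new stereocentre C13 is controlled by the tether, since a two-atom O–Si bridge can only span two cis positions, so silicon ends up β like O11, as the target requires. Site selectivity holds because the only other γ carbon, C9, has its hydrogen on the α face and no primary γ C–H bond exists, and chemoselectivity relies on strained norbornene beating the C15=C16 alkene, cis-disubstituted and flanked by the branched C14 and C17, as hydrogen acceptor. Because C8 holds O11 equatorial the reacting conformer is the ring A boat, which is why high temperature and raised catalyst loading are planned and why this step carries the risk of the route.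

Step 14
Reactants: 17 oxasilolane
Product: 18 cis-1,3-diol (C11 β-OH; C13 β-OH)
Conditions: 30% aq H2O2, KHCO3, THF/MeOH, 50 °C
Reagents that add atoms: hydrogen peroxide (OO)
Why: Tamao–Fleming oxidation: hydroperoxide adds to the alkoxysilane and the C13–Si bond migrates to oxygen with retention, the fluoride-free medium sparing both silyl ethers and the unactivated alkene.

Step 15
Reactants: 18 cis-1,3-diol
Product: 19 C11 methyl ether (free C13 β-OH)
Conditions: Me3OBF4 (1.1 equiv), 1,8-bis(dimethylamino)naphthalene, 4 Å MS, CH2Cl2, 0 °C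
Reagents that add atoms: trimethyloxonium tetrafluoroborate (C[O+](C)C.F[B-](F)(F)F)
Why: Site-selective O-methylation with a Meerwein salt: O11 lies between two CH2 groups whereas O13 is gauche to the axial C14–C15 bond at the ring fusion, so limiting reagent should favour O11 and unreacted diol can be recycled.

Step 16
Reactants: 19 C11 methyl ether
Product: 20 C13 TBS ether
Conditions: TBSOTf, 2,6-lutidine, CH2Cl2, 0 °C
Reagents that add atoms: tert-butyldimethylsilyl triflate (CC(C)(C)[Si](C)(C)OS(=O)(=O)C(F)(F)F)
Why: O-Silylation with the reactive triflate covers the hindered secondary hydroxyl for the oxidation and organolithium steps ahead.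

Step 17
Reactants: 20 C13 TBS ether
Product: 21 C18 alcohol (C13 OTBS and C7 OTIPS kept)
Conditions: CSA (cat.), MeOH/CH2Cl2, 0 °C
Reagents that add atoms: none
Why: Acid-catalysed methanolysis removes a primary TBS ether faster than a hindered secondary TBS ether or a neopentyl TIPS ether.

Step 18
Reactants: 21 C18 alcohol
Product: 22 C18 aldehyde
Conditions: Dess–Martin periodinane, pyridine, CH2Cl2, 0 °C
Reagents that add atoms: none
Why: Buffered Dess–Martin oxidation is neutral enough to keep the β,γ-unsaturated aldehyde from epimerising at C17 or moving the alkene into conjugation, and the crude aldehyde is used at once.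

Step 19
Reactants: 22 C18 aldehyde
Product: 23 1,1-dibromoalkene (C18H=C19Br2)
Conditions: CBr4, PPh3, 2,6-lutidine, CH2Cl2, 0 °C
Reagents that add atoms: tetrabromomethane (BrC(Br)(Br)Br)
Why: Corey–Fuchs dibromoolefination is a non-basic Wittig-type reaction and therefore safe for the sensitive C17 centre.

Step 20
Reactants: 23 1,1-dibromoalkene
Product: 25 methyl alkyne (C18≡C19–CH3), via lithium acetylide 24 (not isolated)
Conditions: n-BuLi (2.1 equiv), THF, −78 °C; MeI, −78 °C → rt
Reagents that add atoms: iodomethane (CI)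
Why: Second stage of the Corey–Fuchs sequence: bromine–lithium exchange, rearrangement and deprotonation give the acetylide, which is C-methylated in the same flask to bring in the C19 methyl group.

Step 21
Reactants: 25 methyl alkyne
Product: 27 (E)-vinyl iodide (C18H=C19(CH3)I; C17 trans to I), via alkenylzirconocene chloride 26 (not isolated)
Conditions: Cp2Zr(H)Cl, THF, rt; I2, −78 °C
Reagents that add atoms: iodine (II)
Why: Syn hydrozirconation places zirconium on the alkyne carbon next to the small methyl group and away from the branched C17, and iodinolysis with retention fixes the 18E geometry, the hindered ring alkene reacting far more slowly than the alkyne.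

Step 22
Reactants: 27 (E)-vinyl iodide
Product: 28 diol (C7 CH2OH; C13 β-OH)
Conditions: 48% aq HF, MeCN, rt
Reagents that add atoms: none
Why: Acidic fluoride desilylation removes TIPS and TBS in one operation at a stage where no acid-labile group is present.

Step 23
Reactants: 28 diol
Product: 29 C7 aldehyde (free C13 β-OH)
Conditions: TEMPO (cat.), PhI(OAc)2, CH2Cl2, rt
Reagents that add atoms: none
Why: Oxoammonium oxidation prefers primary over secondary alcohols, the aldehyde has no α-hydrogen, and lactol formation with O13 is barred because it would need C8, O11 and O13 triaxial on ring A.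

Step 24
Reactants: 29 C7 aldehyde
Product: 31 C13 carbamate aldehyde, via N-trichloroacetyl carbamate 30 (not isolated)
Conditions: Cl3CC(O)NCO, CH2Cl2, 0 °C; K2CO3 (cat.), MeOH, 0 °C
Reagents that add atoms: trichloroacetyl isocyanate (O=C=NC(=O)C(Cl)(Cl)Cl)
Why: Carbamoylation with an acyl isocyanate followed by methanolysis of the activating acyl group converts the only hydroxyl present into the primary carbamate after all strongly basic steps are over.

Step 25
Reactants: 31 C13 carbamate aldehyde
Product: 32 decalin fragment with (E)-C6 vinylboronic acid pinacol ester and C19 iodide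
Conditions: CrCl2, Cl2CHBpin, LiI, THF, rt
Reagents that add atoms: 2-(dichloromethyl)-4,4,5,5-tetramethyl-1,3,2-dioxaborolane (ClC(Cl)B1OC(C)(C)C(C)(C)O1)
Why: Takai-type boryl olefination through a geminal dichromium reagent gives the (E)-alkenylboronate from the non-enolisable neopentyl aldehyde, and without a nickel salt CrCl2 leaves the vinyl iodide and the carbamate alone.

Step 26
Reactants: 33 N-Boc-D-alaninal
Product: 35 tert-butyl N-[(2R,3S,4S)-3-hydroxy-4-methylhex-5-en-2-yl]carbamate, via diisopinocampheylborinate 34 (not isolated)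
Conditions: trans-2-butene, n-BuLi, KOt-Bu, THF, −78 → −45 °C; (−)-Ipc2BOMe, −78 °C; BF3·OEt2; 33, −78 °C; NaOH, H2O2
Reagents that add atoms: trans-but-2-ene (C/C=C/C)
Why: Brown crotylboration: the (E)-crotylborane reacts through a chair transition state to give the anti C24/C25 pair, and the isopinocampheyl groups derived from (+)-α-pinene direct attack to the Si face of the aldehyde, which coincides with Felkin control and gives the 25,26-anti amino alcohol.

Step 27
Reactants: 35 tert-butyl N-[(2R,3S,4S)-3-hydroxy-4-methylhex-5-en-2-yl]carbamate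
Product: 37 N-[(2R,3S,4S)-3-hydroxy-4-methylhex-5-en-2-yl]acetamide, via amino alcohol hydrochloride 36 (not isolated)
Conditions: HCl (4 M in dioxane), 0 °C; concentrate; Ac2O (1.05 equiv), Et3N, CH2Cl2, 0 °C
Reagents that add atoms: acetic anhydride (CC(=O)OC(C)=O)
Why: Acidolysis of the Boc group and chemoselective N-acetylation (amine far more nucleophilic than the secondary alcohol) install the final acetamide early, so that no nitrogen manipulation is left for the polyene stage.

Step 28
Reactants: 37 N-[(2R,3S,4S)-3-hydroxy-4-methylhex-5-en-2-yl]acetamide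
Product: 38 1-[(4R,5S)-5-[(2S)-but-3-en-2-yl]-2,2,4-trimethyl-1,3-oxazolidin-3-yl]ethan-1-one
Conditions: Me2C(OMe)2, CSA (cat.), toluene, 80 °C
Reagents that add atoms: 2,2-dimethoxypropane (COC(C)(C)OC)
Why: Acid-catalysed N,O-acetalisation ties O25 and N26 into a cis-4,5-disubstituted oxazolidine, protecting both with one group and removing the N–H that would otherwise close onto the C23 aldehyde as a five-membered hemiaminal.

Step 29
Reactants: 38 N-acetyl oxazolidine alkene
Product: 40 (2R)-2-[(4R,5S)-3-acetyl-2,2,4-trimethyl-1,3-oxazolidin-5-yl]propanal, via secondary ozonide 39 (not isolated)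
Conditions: O3, CH2Cl2, −78 °C; PPh3
Reagents that add atoms: ozone ([O-][O+]=O)
Why: Ozonolysis with reductive work-up cleaves the terminal alkene to the C23 aldehyde under neutral conditions that do not epimerise C24, and the aldehyde is used directly.

Step 30
Reactants: 41 (S)-but-3-yn-2-ol
Product: 42 (S)-but-3-yn-2-yl methanesulfonate
Conditions: MsCl, Et3N, CH2Cl2, −78 °C
Reagents that add atoms: methanesulfonyl chloride (CS(=O)(=O)Cl)
Why: O-Sulfonylation leaves the stereocentre untouched and provides the leaving group for the palladium step.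

Step 31
Reactants: 40 C23 aldehyde; 42 (S)-but-3-yn-2-yl methanesulfonate
Product: 44 (2S,3R,4R)-2-[(4R,5S)-3-acetyl-2,2,4-trimethyl-1,3-oxazolidin-5-yl]-4-methylhex-5-yn-3-ol, via (M)-allenylzinc 43 (not isolated)
Conditions: Pd(OAc)2 (5 mol %), PPh3 (5 mol %), Et2Zn (3 equiv), THF, −78 → −20 °C
Reagents that add atoms: none
Why: Marshall propargylation: zerovalent palladium displaces the mesylate in anti SN2′ fashion, Et2Zn transmetalates to the chiral allenylzinc, and its cyclic SE2′ addition gives the 22,23-anti alcohol under reagent control that is matched with Felkin (23,24-syn) and 1,3-anti induction from the aldehyde.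

Step 32
Reactants: 44 homopropargylic alcohol
Product: 45 (2S,3R,4R,5E)-2-[(4R,5S)-3-acetyl-2,2,4-trimethyl-1,3-oxazolidin-5-yl]-4-methyl-6-(tributylstannyl)hex-5-en-3-ol
Conditions: Bu3SnH, PdCl2(PPh3)2 (cat.), THF, 0 °C
Reagents that add atoms: tributylstannane (CCCC[SnH](CCCC)CCCC)
Why: Palladium-catalysed syn hydrostannation of a terminal alkyne with a branched propargylic carbon places tin at the terminus and fixes the 20E geometry.

Step 33
Reactants: 46 but-2-yn-1-ol
Product: 48 (Z)-3-iodobut-2-en-1-ol, via cyclic alkenylalanate 47 (not isolated)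
Conditions: NaAlH2(OCH2CH2OMe)2, Et2O, 0 °C → rt; I2, THF, −78 °C
Reagents that add atoms: iodine (II)
Why: Hydroxyl-directed trans hydroalumination of the propargylic alcohol puts aluminium on the distal carbon in a five-membered chelate, and iodinolysis with retention gives the Z iodide that encodes the 4Z alkene.

Step 34
Reactants: 48 (Z)-3-iodobut-2-en-1-ol
Product: 50 ethyl (2E,4Z)-5-iodohexa-2,4-dienoate, via (Z)-3-iodobut-2-enal 49 (not isolated)
Conditions: MnO2, Ph3P=CHCO2Et, CH2Cl2, rt
Reagents that add atoms: ethyl (triphenylphosphoranylidene)acetate (CCOC(=O)C=P(c1ccccc1)(c1ccccc1)c1ccccc1)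
Why: Tandem allylic oxidation and Wittig olefination traps the isomerisation-prone Z enal as it forms, the stabilised ylide giving the 2E alkene.

Step 35
Reactants: 50 ethyl (2E,4Z)-5-iodohexa-2,4-dienoate
Product: 51 (2E,4Z)-5-iodohexa-2,4-dienoic acid
Conditions: LiOH, THF/MeOH/H2O, rt; aq HCl
Reagents that add atoms: lithium hydroxide ([Li+].[OH-])
Why: Mild saponification frees the acid without disturbing either alkene geometry.

Step 36
Reactants: 32 decalin fragment; 45 alkenylstannane
Product: 52 C6–C27 diene alcohol (18E,20E; free C23 OH; C6 boronate kept)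
Conditions: Pd2(dba)3 (cat.), AsPh3, NMP, rt
Reagents that add atoms: none
Why: Stille cross-coupling: zerovalent palladium inserts into the C19–I bond and takes the alkenyl group from tin with retention at both alkenes, while the pinacol boronate stays inert in the absence of base or fluoride and the hydroxyl, carbamate and N,O-acetal are tolerated.

Step 37
Reactants: 52 diene alcohol; 51 (2E,4Z)-5-iodohexa-2,4-dienoic acid
Product: 54 seco ester (O23 acylated; C5 iodide; C6 boronate), via mixed anhydride 53 (not isolated)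
Conditions: 2,4,6-Cl3C6H2COCl, Et3N, toluene, rt; 52, DMAP, rt
Reagents that add atoms: none
Why: Yamaguchi esterification: the mixed anhydride acylates DMAP and then the only free hydroxyl, the hindered O23, the carbamate nitrogen being too poor a nucleophile to compete and the mild conditions preserving the 4Z geometry.

Step 38
Reactants: 54 seco ester
Product: 55 macrolactone with O25/N26 isopropylidene group
Conditions: Pd(PPh3)4 (cat.), TlOEt, THF/H2O, rt, high dilution
Reagents that add atoms: none
Why: Intramolecular Suzuki–Miyaura coupling at high dilution closes the 16-membered ring at C5–C6 with retention at both alkenes, thallium ethoxide speeding transmetalation of the hindered boronate so that ester and carbamate see base only briefly.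

Step 39
Reactants: 55 protected macrolactone
Product: 56 superstolide A
Conditions: TFA/H2O/CH2Cl2, 0 °C
Reagents that add atoms: none
Why: Acid hydrolysis of the N,O-isopropylidene aminal frees the C25 hydroxyl and the acetamide N–H in one operation, while lactone, carbamate, methyl ether and polyenes withstand brief cold aqueous acid and no stereocentre is touched.

**Compound list**

1 | benzoic acid | OC(=O)c1ccccc1 | starting material
2 | 1-methylcyclohexa-2,5-diene-1-carboxylic acid | CC1(C(=O)O)C=CCC=C1 | intermediate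
3 | methyl 1-methylcyclohexa-2,5-diene-1-carboxylate | COC(=O)C1(C)C=CCC=C1 | intermediate
4 | methyl 1-methyl-4-oxocyclohexa-2,5-diene-1-carboxylate | COC(=O)C1(C)C=CC(=O)C=C1 | intermediate
5 | but-3-en-2-one | CC(=O)C=C | starting material
6 | 2-(tert-butyldimethylsilyloxy)buta-1,3-diene | C=CC(=C)O[Si](C)(C)C(C)(C)C | intermediate
7 | cis-decalin enone ester | CC(C)(C)[Si](C)(C)OC1=CC[C@@H]2C(=O)C=C[C@](C)(C(=O)OC)[C@@H]2C1 | intermediate
8 | diol (C15 β-OH, C7 OH) | CC(C)(C)[Si](C)(C)OC1=CC[C@@H]2[C@H](O)C=C[C@](C)(CO)[C@@H]2C1 | intermediate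
9 | C7 TIPS ether | CC(C)(C)[Si](C)(C)OC1=CC[C@@H]2[C@H](O)C=C[C@](C)(CO[Si](C(C)C)(C(C)C)C(C)C)[C@@H]2C1 | intermediate
10 | C15 β-(tributylstannyl)methyl ether | CC(C)(C)[Si](C)(C)OC1=CC[C@@H]2[C@H](OC[Sn](CCCC)(CCCC)CCCC)C=C[C@](C)(CO[Si](C(C)C)(C(C)C)C(C)C)[C@@H]2C1 | intermediate
11 | homoallylic alcohol enol ether (not isolated) | CC(C)(C)[Si](C)(C)OC1=CC[C@@H]2C=C[C@H](CO)[C@](C)(CO[Si](C(C)C)(C(C)C)C(C)C)[C@@H]2C1 | intermediate
12 | hydroxy ketone | O=C1CC[C@@H]2C=C[C@H](CO)[C@](C)(CO[Si](C(C)C)(C(C)C)C(C)C)[C@@H]2C1 | intermediate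
13 | ketone (C18 OTBS, C7 OTIPS) | O=C1CC[C@@H]2C=C[C@H](CO[Si](C)(C)C(C)(C)C)[C@](C)(CO[Si](C(C)C)(C(C)C)C(C)C)[C@@H]2C1 | intermediate
14 | 13-deoxy alcohol (C11 β-OH) | O[C@@H]1CC[C@@H]2C=C[C@H](CO[Si](C)(C)C(C)(C)C)[C@](C)(CO[Si](C(C)C)(C(C)C)C(C)C)[C@@H]2C1 | intermediate
15 | diethylsilane | CC[SiH2]CC | starting material
16 | C11 diethyl(hydrido)silyl ether (key-step precursor) | CC[SiH](CC)O[C@@H]1CC[C@@H]2C=C[C@H](CO[Si](C)(C)C(C)(C)C)[C@](C)(CO[Si](C(C)C)(C(C)C)C(C)C)[C@@H]2C1 | intermediate
17 | oxasilolane bridging O11 and C13 (key-step product) | CC[Si]1(CC)O[C@@H]2C[C@H]1[C@@H]3C=C[C@H](CO[Si](C)(C)C(C)(C)C)[C@](C)(CO[Si](C(C)C)(C(C)C)C(C)C)[C@@H]3C2 | intermediate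
18 | cis-1,3-diol | O[C@@H]1C[C@H](O)[C@@H]2C=C[C@H](CO[Si](C)(C)C(C)(C)C)[C@](C)(CO[Si](C(C)C)(C(C)C)C(C)C)[C@@H]2C1 | intermediate
19 | C11 methyl ether | CO[C@@H]1C[C@H](O)[C@@H]2C=C[C@H](CO[Si](C)(C)C(C)(C)C)[C@](C)(CO[Si](C(C)C)(C(C)C)C(C)C)[C@@H]2C1 | intermediate
20 | C13 TBS ether | CO[C@@H]1C[C@H](O[Si](C)(C)C(C)(C)C)[C@@H]2C=C[C@H](CO[Si](C)(C)C(C)(C)C)[C@](C)(CO[Si](C(C)C)(C(C)C)C(C)C)[C@@H]2C1 | intermediate
21 | C18 alcohol | CO[C@@H]1C[C@H](O[Si](C)(C)C(C)(C)C)[C@@H]2C=C[C@H](CO)[C@](C)(CO[Si](C(C)C)(C(C)C)C(C)C)[C@@H]2C1 | intermediate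
22 | C18 aldehyde | CO[C@@H]1C[C@H](O[Si](C)(C)C(C)(C)C)[C@@H]2C=C[C@H](C=O)[C@](C)(CO[Si](C(C)C)(C(C)C)C(C)C)[C@@H]2C1 | intermediate
23 | 1,1-dibromoalkene | CO[C@@H]1C[C@H](O[Si](C)(C)C(C)(C)C)[C@@H]2C=C[C@H](C=C(Br)Br)[C@](C)(CO[Si](C(C)C)(C(C)C)C(C)C)[C@@H]2C1 | intermediate
24 | lithium acetylide (not isolated) | CO[C@@H]1C[C@H](O[Si](C)(C)C(C)(C)C)[C@@H]2C=C[C@H](C#C[Li])[C@](C)(CO[Si](C(C)C)(C(C)C)C(C)C)[C@@H]2C1 | intermediate
25 | methyl alkyne | CO[C@@H]1C[C@H](O[Si](C)(C)C(C)(C)C)[C@@H]2C=C[C@H](C#CC)[C@](C)(CO[Si](C(C)C)(C(C)C)C(C)C)[C@@H]2C1 | intermediate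
26 | alkenylzirconocene chloride (not isolated) | CO[C@@H]1C[C@H](O[Si](C)(C)C(C)(C)C)[C@@H]2C=C[C@H](/C=C(C)/[Zr](Cl)(C3C=CC=C3)C3C=CC=C3)[C@](C)(CO[Si](C(C)C)(C(C)C)C(C)C)[C@@H]2C1 | intermediate
27 | (E)-vinyl iodide | CO[C@@H]1C[C@H](O[Si](C)(C)C(C)(C)C)[C@@H]2C=C[C@H](/C=C(C)/I)[C@](C)(CO[Si](C(C)C)(C(C)C)C(C)C)[C@@H]2C1 | intermediate
28 | diol (C7 OH, C13 β-OH) | CO[C@@H]1C[C@H](O)[C@@H]2C=C[C@H](/C=C(C)/I)[C@](C)(CO)[C@@H]2C1 | intermediate
29 | C7 aldehyde | CO[C@@H]1C[C@H](O)[C@@H]2C=C[C@H](/C=C(C)/I)[C@](C)(C=O)[C@@H]2C1 | intermediate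
30 | N-trichloroacetyl carbamate (not isolated) | CO[C@@H]1C[C@H](OC(=O)NC(=O)C(Cl)(Cl)Cl)[C@@H]2C=C[C@H](/C=C(C)/I)[C@](C)(C=O)[C@@H]2C1 | intermediate
31 | C13 carbamate aldehyde | CO[C@@H]1C[C@H](OC(N)=O)[C@@H]2C=C[C@H](/C=C(C)/I)[C@](C)(C=O)[C@@H]2C1 | intermediate
32 | decalin fragment (C6 boronate, C19 iodide) | CO[C@@H]1C[C@H](OC(N)=O)[C@@H]2C=C[C@H](/C=C(C)/I)[C@](C)(/C=C/B3OC(C)(C)C(C)(C)O3)[C@@H]2C1 | intermediate
33 | N-Boc-D-alaninal | O=C[C@@H](C)NC(=O)OC(C)(C)C | starting material
34 | diisopinocampheylborinate (not isolated) | C=C[C@H](C)[C@H](OB([C@@H]1C[C@@H]2C[C@H]([C@H]1C)C2(C)C)[C@@H]1C[C@@H]2C[C@H]([C@H]1C)C2(C)C)[C@@H](C)NC(=O)OC(C)(C)C | intermediate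
35 | tert-butyl N-[(2R,3S,4S)-3-hydroxy-4-methylhex-5-en-2-yl]carbamate | C=C[C@H](C)[C@H](O)[C@@H](C)NC(=O)OC(C)(C)C | intermediate
36 | amino alcohol hydrochloride (not isolated) | C=C[C@H](C)[C@H](O)[C@@H](C)[NH3+].[Cl-] | intermediate
37 | N-[(2R,3S,4S)-3-hydroxy-4-methylhex-5-en-2-yl]acetamide | C=C[C@H](C)[C@H](O)[C@@H](C)NC(C)=O | intermediate
38 | N-acetyl oxazolidine alkene | C=C[C@H](C)[C@@H]1OC(C)(C)N(C(C)=O)[C@@H]1C | intermediate
39 | secondary ozonide (not isolated; ozonide carbon undefined) | C1OOC(O1)[C@H](C)[C@@H]2OC(C)(C)N(C(C)=O)[C@@H]2C | intermediate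
40 | C23 aldehyde | O=C[C@H](C)[C@@H]1OC(C)(C)N(C(C)=O)[C@@H]1C | intermediate
41 | (S)-but-3-yn-2-ol | C#C[C@H](C)O | starting material
42 | (S)-but-3-yn-2-yl methanesulfonate | C#C[C@H](C)OS(C)(=O)=O | intermediate
43 | (M)-buta-1,2-dienyl(ethyl)zinc (not isolated) | CC[Zn]C([H])=[C@]=C([H])C | intermediate
44 | homopropargylic alcohol (C20–C27) | C#C[C@@H](C)[C@@H](O)[C@H](C)[C@@H]1OC(C)(C)N(C(C)=O)[C@@H]1C | intermediate
45 | (E)-alkenylstannane (C20–C27) | CCCC[Sn](CCCC)(CCCC)/C=C/[C@@H](C)[C@@H](O)[C@H](C)[C@@H]1OC(C)(C)N(C(C)=O)[C@@H]1C | intermediate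
46 | but-2-yn-1-ol | CC#CCO | starting material
47 | cyclic alkenylalanate, sodium salt (not isolated) | CC1=CCO[Al-]1(OCCOC)OCCOC.[Na+] | intermediate
48 | (Z)-3-iodobut-2-en-1-ol | C/C(I)=C/CO | intermediate
49 | (Z)-3-iodobut-2-enal (not isolated) | C/C(I)=C/C=O | intermediate
50 | ethyl (2E,4Z)-5-iodohexa-2,4-dienoate | CCOC(=O)/C=C/C=C(C)\I | intermediate
51 | (2E,4Z)-5-iodohexa-2,4-dienoic acid | OC(=O)/C=C/C=C(C)\I | intermediate
52 | C6–C27 diene alcohol | CO[C@@H]1C[C@H](OC(N)=O)[C@@H]2C=C[C@H](/C=C(C)/C=C/[C@@H](C)[C@@H](O)[C@H](C)[C@@H]3OC(C)(C)N(C(C)=O)[C@@H]3C)[C@](C)(/C=C/B4OC(C)(C)C(C)(C)O4)[C@@H]2C1 | intermediate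
53 | mixed 2,4,6-trichlorobenzoic anhydride (not isolated) | O=C(OC(=O)/C=C/C=C(C)\I)c1c(Cl)cc(Cl)cc1Cl | intermediate
54 | seco ester | CO[C@@H]1C[C@H](OC(N)=O)[C@@H]2C=C[C@H](/C=C(C)/C=C/[C@@H](C)[C@@H](OC(=O)/C=C/C=C(C)\I)[C@H](C)[C@@H]3OC(C)(C)N(C(C)=O)[C@@H]3C)[C@](C)(/C=C/B4OC(C)(C)C(C)(C)O4)[C@@H]2C1 | intermediate
55 | macrolactone with O25/N26 isopropylidene group | CO[C@@H]1C[C@H](OC(N)=O)[C@@H]2C=C[C@@H]3/C=C(C)/C=C/[C@@H](C)[C@H]([C@H](C)[C@@H]4OC(C)(C)N(C(C)=O)[C@@H]4C)OC(=O)/C=C/C=C(C)\C=C\[C@]3(C)[C@@H]2C1 | intermediate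
56 | superstolide A (8R,9R,11S,13S,14R,17R,22R,23R,24R,25S,26R; 2E,4Z,6E,18E,20E) | CO[C@@H]1C[C@H](OC(N)=O)[C@@H]2C=C[C@@H]3/C=C(C)/C=C/[C@@H](C)[C@H]([C@H](C)[C@H](O)[C@@H](C)NC(C)=O)OC(=O)/C=C/C=C(C)\C=C\[C@]3(C)[C@@H]2C1 | target

**Count.** Total steps: 39. Longest linear sequence: 28 steps from benzoic acid (steps 1–3, 5–25, 36–39).

**Steps most likely to fail**

1. Step 13.
   - What may go wrong: the ring A boat may be too sparsely populated for C–H cleavage to compete with catalyst decay. The iridium hydride may instead hydrogenate, isomerise or hydrosilylate C15=C16.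
   - Fallback: oxygen is delivered from O11 to an alkene instead of to a C–H bond. The path sets out from ketone 13 and returns at diol 18.
   - Kinetic deprotonation on the less hindered C12 side with in-flask dehydrogenation (LDA, THF, −78 °C; N-tert-butylbenzenesulfinimidoyl chloride) would give the C12=C13 enone F1.
   - Luche reduction (NaBH4, CeCl3, MeOH), with hydride entering from the α face, would give the β allylic alcohol F2.
   - Hydroxyl-directed epoxidation (VO(acac)2, t-BuOOH) leaves the isolated C15=C16 alkene alone and would give the β epoxy alcohol F3.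
   - Dess–Martin oxidation would give the epoxy ketone F4.
   - Reductive cleavage of the Cα–O bond (SmI2, THF/MeOH, −90 °C) would give the β-hydroxy ketone F5, with O13 already β.
   - NaBH4 as in step 11 would then give 18.

2. Step 5.
   - What may go wrong: discrimination between the two enantiotopic alkenes or between the methyl and ester faces may be poor. The cycloaddition next to the quaternary carbon may be slow. The strong Lewis acid may trigger dienone–phenol rearrangement.
   - Fallback: a stoichiometric auxiliary with separation of diastereomers replaces catalysis. The path sets out from acid 2 and returns at diol 8.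
   - Acid 2 would be esterified with (−)-menthol (DCC, DMAP) to the menthyl ester F6 and oxidised as in step 3 to the menthyl dienone F7.
   - F7 would be combined with 6 under an achiral Lewis acid (Me2AlCl, CH2Cl2, −40 °C). Addition to the two C=C bonds now gives diastereomers.
   - The wanted adduct F8, its configuration secured by X-ray analysis, would be separated by chromatography or crystallisation from the unwanted diastereomer F9.
   - DIBAL-H as in step 6 cleaves the auxiliary from F8 and delivers 8.

3. Step 9.
   - What may go wrong: bond formation on the concave face next to the quaternary C8 may be outrun by a 1,2-shift or by simple protonation of the carbanion.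
   - Fallback: a neutral thermal [2,3]-shift through a carbene replaces the carbanion. The path sets out from allylic alcohol 9 and returns at alcohol 11.
   - Heating 9 with N,N-dimethylformamide dimethyl acetal (xylene, 140 °C, Büchi rearrangement) would transfer a CONMe2 group suprafacially from the β C15–O bond to C17 and give the β,γ-unsaturated amide F10.
   - LiH2NBH3 (THF, 0 °C) reduces the amide to 11, and aqueous acid as in step 9 then gives 12.

**Further compounds**

F1 | step 13 | C12=C13 enone | O=C1C=C[C@@H]2C=C[C@H](CO[Si](C)(C)C(C)(C)C)[C@](C)(CO[Si](C(C)C)(C(C)C)C(C)C)[C@@H]2C1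
F2 | step 13 | β allylic alcohol | O[C@@H]1C=C[C@@H]2C=C[C@H](CO[Si](C)(C)C(C)(C)C)[C@](C)(CO[Si](C(C)C)(C(C)C)C(C)C)[C@@H]2C1
F3 | step 13 | β epoxy alcohol | O[C@@H]1[C@@H]3O[C@@H]3[C@@H]2C=C[C@H](CO[Si](C)(C)C(C)(C)C)[C@](C)(CO[Si](C(C)C)(C(C)C)C(C)C)[C@@H]2C1
F4 | step 13 | epoxy ketone | O=C1[C@@H]3O[C@@H]3[C@@H]2C=C[C@H](CO[Si](C)(C)C(C)(C)C)[C@](C)(CO[Si](C(C)C)(C(C)C)C(C)C)[C@@H]2C1
F5 | step 13 | β-hydroxy ketone (C13 β-OH) | O=C1C[C@H](O)[C@@H]2C=C[C@H](CO[Si](C)(C)C(C)(C)C)[C@](C)(CO[Si](C(C)C)(C(C)C)C(C)C)[C@@H]2C1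
F6 | step 5 | (−)-menthyl 1-methylcyclohexa-2,5-diene-1-carboxylate | CC(C)[C@@H]1CC[C@@H](C)C[C@H]1OC(=O)C2(C)C=CCC=C2
F7 | step 5 | (−)-menthyl 1-methyl-4-oxocyclohexa-2,5-diene-1-carboxylate | CC(C)[C@@H]1CC[C@@H](C)C[C@H]1OC(=O)C2(C)C=CC(=O)C=C2
F8 | step 5 | menthyl ester analogue of 7 (wanted diastereomer) | CC(C)(C)[Si](C)(C)OC1=CC[C@@H]2C(=O)C=C[C@](C)(C(=O)O[C@@H]3C[C@H](C)CC[C@H]3C(C)C)[C@@H]2C1
F9 | step 5 | menthyl ester adduct with antipodal decalin core (unwanted diastereomer) | CC(C)(C)[Si](C)(C)OC1=CC[C@H]2C(=O)C=C[C@@](C)(C(=O)O[C@@H]3C[C@H](C)CC[C@H]3C(C)C)[C@H]2C1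
F10 | step 9 | C17 β-N,N-dimethylcarboxamide | CC(C)(C)[Si](C)(C)OC1=CC[C@@H]2C=C[C@H](C(=O)N(C)C)[C@](C)(CO[Si](C(C)C)(C(C)C)C(C)C)[C@@H]2C1
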